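**Retrosynthetic overview**
- C5=C6 (Z): Wittig reaction of the C6 lactol with the ylide made from 5-bromopentanoic acid and PPh3; the lactol comes from the γ-lactone by hydride reduction.
- C12–C13: Ni–H hydroalkylation joining the C12 bromide of a bromohydrin lactone to the terminal alkyne of (3S,7R)-oct-1-yne-3,7-diol (proposed new step; sets C12 and the E-alkene).
- C11–OH/C12–Br: bromohydrin formation on the cyclopentene-fused γ-lactone.
- γ-Lactone: Baeyer–Villiger ring expansion of racemic cis-bicyclo[3.2.0]hept-2-en-6-one (cyclobutanone to γ-butyrolactone; enzymatic, fixes C8 and C9). The cyclopentane is bought inside the ketone; the lactone is the only ring formed and is opened in the last step.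
- Alkynediol: (R)-δ-hexalactone plus lithium (trimethylsilyl)acetylide, then asymmetric transfer hydrogenation (C15) and desilylation.

Assumption: the enantiopure δ-lactone and the racemic bicyclic ketone are taken as catalogue compounds.

**Route**

Step 1
Reactants: 1 (R)-δ-hexalactone [(6R)-6-methyloxan-2-one]; 2 lithium (trimethylsilyl)acetylide (LiC≡CSiMe3)
Product: 3 (7R)-7-hydroxy-1-(trimethylsilyl)oct-1-yn-3-one
Conditions: 2 (1.1 equiv, 0.5 M in THF), THF, −78 °C; AcOH, −78 °C
Reagents that add atoms: none
Why: Acyl substitution of a δ-lactone by a lithium acetylide stops at the lithium hemiketalate at −78 °C and gives the ynone only on the cold acidic quench, so one acetylide adds; the C19 stereocentre comes from 1 and is not touched.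

Step 2
Reactants: 3 (7R)-7-hydroxy-1-(trimethylsilyl)oct-1-yn-3-one
Product: 5 (3S,7R)-oct-1-yne-3,7-diol, via TMS-alkynediol 4 (not isolated)
Conditions: Ru[(S,S)-TsNCH(Ph)CH(Ph)NH](η6-p-cymene) (1 mol%), i-PrOH, 25 °C; evaporate; K2CO3 (0.2 equiv), MeOH, 25 °C
Reagents that add atoms: none
Why: Noyori–Ikariya asymmetric transfer hydrogenation of an α,β-acetylenic ketone, where the (S,S)-catalyst gives the (S)-propargylic alcohol under reagent control (sets C15, remote C19 has no influence), followed by methanolysis of the C(sp)–Si bond.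

Step 3
Reactants: 6 (±)-cis-bicyclo[3.2.0]hept-2-en-6-one
Product: 7 (1S,5R)-2-oxabicyclo[3.3.0]oct-6-en-3-one
Conditions: cyclohexanone monooxygenase (Acinetobacter calcoaceticus NCIMB 9871, cell-free extract), glucose dehydrogenase, NADP+ (cat.), D-glucose, air, KH2PO4/K2HPO4 buffer pH 7.5, 25 °C; SiO2 chromatography
Reagents that add atoms: dioxygen, O=O
Why: Baeyer–Villiger ring expansion of the cyclobutanone to a γ-lactone by 1,2-shift of the bridgehead carbon to oxygen with retention; the enzyme runs a regiodivergent parallel kinetic resolution, so only the (1R,5S)-ketone gives 7 (fixes C8 and C9) and the (1S,5R)-ketone gives the separable 3-oxa regioisomer (maximum yield 50%).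

Step 4
Reactants: 7 (1S,5R)-2-oxabicyclo[3.3.0]oct-6-en-3-one
Product: 8 (3aS,4R,5R,6aS)-4-bromo-5-hydroxyhexahydro-2H-cyclopenta[b]furan-2-one
Conditions: NBS (1.1 equiv), acetone/H2O 4:1, 0 → 25 °C
Reagents that add atoms: N-bromosuccinimide, O=C1CCC(=O)N1Br; water, O
Why: Bromohydrin formation, in which the bromonium ion forms on the convex β-face and water opens it anti at C11, the carbon remote from the ring fusion, giving 11α-OH and 12β-Br (sets C11).

Step 5
Reactants: 8 (3aS,4R,5R,6aS)-4-bromo-5-hydroxyhexahydro-2H-cyclopenta[b]furan-2-one; 5 (3S,7R)-oct-1-yne-3,7-diol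
Product: 9 (3aR,4R,5R,6aS)-4-[(1E,3S,7R)-3,7-dihydroxyoct-1-en-1-yl]-5-hydroxyhexahydro-2H-cyclopenta[b]furan-2-one
Conditions: NiBr2·glyme (10 mol%), 4,4′-di-tert-butyl-2,2′-bipyridine (12 mol%), (EtO)2MeSiH (2.5 equiv), KF (2.5 equiv), DMA, 25 °C, 5 (1.5 equiv) by syringe pump; aq. NH4Cl work-up
Reagents that add atoms: none
Why: Proposed new method: a bipyridine-ligated Ni–H (from NiBr2·glyme, the silane and KF) should add syn and anti-Markovnikov across the terminal alkyne of 5 (Ni on the unhindered C13), the resulting (E)-alkenylnickel abstracts bromine from 8, and the planar C12 radical is recaptured at nickel on the convex β-face, anti to the C11 hydroxyl and the cis-fused lactone, before C(sp3)–C(sp2) reductive elimination, so the C12–C13 bond, the E-alkene and the 12β configuration are set together while C15 and C19 are untouched; the closest known reactions are Ni–H reductive hydroalkylation of alkenes with secondary alkyl halides, Cu–H/Ni E-selective hydroalkylation of terminal alkynes with primary alkyl iodides, and nickel-catalysed reductive alkenylation of this bromohydrin class with alkenyl halides, none shown for a free propargylic diol with a secondary β-hydroxy bromide.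

Step 6
Reactants: 9 (3aR,4R,5R,6aS)-4-[(1E,3S,7R)-3,7-dihydroxyoct-1-en-1-yl]-5-hydroxyhexahydro-2H-cyclopenta[b]furan-2-one
Product: 10 (3aR,4R,5R,6aS)-4-[(1E,3S,7R)-3,7-dihydroxyoct-1-en-1-yl]hexahydro-2H-cyclopenta[b]furan-2,5-diol (mixture of C2 anomers)
Conditions: i-Bu2AlH (5 equiv), THF, −78 °C; MeOH, then aq. KNaC4H4O6
Reagents that add atoms: none
Why: Partial reduction of a γ-lactone by i-Bu2AlH stops at the aluminium lactolate at −78 °C; three further equivalents are consumed by the free hydroxyls, and the alkene and all stereocentres are untouched.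

Step 7
Reactants: 11 5-bromopentanoic acid
Product: 12 (4-carboxybutyl)triphenylphosphonium bromide
Conditions: PPh3 (1.05 equiv), MeCN, reflux
Reagents that add atoms: triphenylphosphine, c1ccc(cc1)P(c1ccccc1)c1ccccc1
Why: SN2 quaternisation of PPh3 by a primary alkyl bromide (phosphonium salt formation).

Step 8
Reactants: 10 (3aR,4R,5R,6aS)-4-[(1E,3S,7R)-3,7-dihydroxyoct-1-en-1-yl]hexahydro-2H-cyclopenta[b]furan-2,5-diol; 12 (4-carboxybutyl)triphenylphosphonium bromide
Product: 14 19(R)-hydroxy prostaglandin F2α, via phosphorus ylide 13 (not isolated)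
Conditions: 12 (6 equiv), KOtBu (12 equiv), THF, 0 °C; then 10, 0 → 25 °C; 1 M HCl to pH 4
Reagents that add atoms: none
Why: Wittig olefination of the open hydroxy-aldehyde form of the lactol with a non-stabilised, lithium-free ylide gives the (Z)-C5=C6 alkene under kinetic control; excess base keeps the hydroxyls as alkoxides and no stereocentre is epimerisable.

**Compound list**

1 | (R)-δ-hexalactone, (6R)-6-methyloxan-2-one | C[C@@H]1CCCC(=O)O1 | starting material
2 | lithium (trimethylsilyl)acetylide | [Li]C#C[Si](C)(C)C | starting material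
3 | (7R)-7-hydroxy-1-(trimethylsilyl)oct-1-yn-3-one | C[C@@H](O)CCCC(=O)C#C[Si](C)(C)C | intermediate
4 | (3S,7R)-1-(trimethylsilyl)oct-1-yne-3,7-diol (TMS-alkynediol) | C[C@@H](O)CCC[C@H](O)C#C[Si](C)(C)C | intermediate
5 | (3S,7R)-oct-1-yne-3,7-diol | C[C@@H](O)CCC[C@H](O)C#C | intermediate
6 | (±)-cis-bicyclo[3.2.0]hept-2-en-6-one (racemate; the (1R,5S) enantiomer that leads to 7 is drawn) | C1=C[C@H]2CC(=O)[C@H]2C1 | starting material
7 | (1S,5R)-2-oxabicyclo[3.3.0]oct-6-en-3-one | C1=C[C@H]2CC(=O)O[C@H]2C1 | intermediate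
8 | (3aS,4R,5R,6aS)-4-bromo-5-hydroxyhexahydro-2H-cyclopenta[b]furan-2-one | Br[C@@H]1[C@H]2CC(=O)O[C@H]2C[C@H]1O | intermediate
9 | (3aR,4R,5R,6aS)-4-[(1E,3S,7R)-3,7-dihydroxyoct-1-en-1-yl]-5-hydroxyhexahydro-2H-cyclopenta[b]furan-2-one | C[C@@H](O)CCC[C@H](O)/C=C/[C@@H]1[C@H]2CC(=O)O[C@H]2C[C@H]1O | intermediate
10 | (3aR,4R,5R,6aS)-4-[(1E,3S,7R)-3,7-dihydroxyoct-1-en-1-yl]hexahydro-2H-cyclopenta[b]furan-2,5-diol (anomer mixture) | C[C@@H](O)CCC[C@H](O)/C=C/[C@@H]1[C@H]2CC(O)O[C@H]2C[C@H]1O | intermediate
11 | 5-bromopentanoic acid | OC(=O)CCCCBr | starting material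
12 | (4-carboxybutyl)triphenylphosphonium bromide | OC(=O)CCCC[P+](c1ccccc1)(c1ccccc1)c1ccccc1.[Br-] | intermediate
13 | potassium 5-(triphenyl-λ5-phosphanylidene)pentanoate (phosphorus ylide) | [K+].[O-]C(=O)CCCC=P(c1ccccc1)(c1ccccc1)c1ccccc1 | intermediate
14 | 19(R)-hydroxy prostaglandin F2α, (5Z,9α,11α,13E,15S,19R)-9,11,15,19-tetrahydroxyprosta-5,13-dien-1-oic acid | C[C@@H](O)CCC[C@H](O)/C=C/[C@@H]1[C@@H](C/C=C\CCCC(=O)O)[C@@H](O)C[C@H]1O | target

**Step count**

Total steps: 8. Longest linear sequence: 5 (6 → 7 → 8 → 9 → 10 → 14; the branch 1 → 3 → 5 → 9 → 10 → 14 is equally long).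

**Steps most likely to fail**

Step 5, the proposed Ni–H hydroalkylation, is the main risk. The alkyne may oligomerise or be semi-reduced, the propargylic hydroxyl may steer Ni–H insertion to the Markovnikov side, KF may close 8 to the epoxide, and 8 may simply be hydrodebrominated. The fallback uses known chemistry, sets out from 5 and comes back at 9. Hydrozirconation of 5 with Cp2Zr(H)Cl (3.3 equiv, two of them consumed by the hydroxyls) in THF, then I2 at 0 °C, gives (1E,3S,7R)-1-iodooct-1-ene-3,7-diol F1. F1 and 8 are then joined by nickel-catalysed reductive cross-electrophile coupling (NiBr2·glyme, 4,4′-di-tert-butyl-2,2′-bipyridine, Zn dust, DMA, 25 °C). The same C12 radical is trapped on the β-face, giving 9 at the cost of one extra step.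

Step 8, the Wittig reaction on the unprotected tetrahydroxy lactol, is the second risk: the polyalkoxide may be poorly soluble and the yield low. The fallback sets out from 9 and comes back at 14. Et3SiCl and imidazole in DMF convert 9 into its tris(triethylsilyl) ether F2. i-Bu2AlH (1.1 equiv) at −78 °C gives the silylated lactol F3. Wittig reaction with ylide 13 (2.5 equiv) gives the tris(triethylsilyl) ether of the target acid F4. Dilute HCl in THF/H2O then removes the three silyl groups to give 14; any 11 → 9 silyl migration is irrelevant because all silyl groups are cleaved.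

Step 1 is the third risk: the tetrahedral adduct may collapse early and take up a second acetylide, and the product equilibrates with its cyclic hemiketal. The fallback sets out from 1 and comes back at 3. Opening 1 with MeNH(OMe)·HCl and i-PrMgCl in THF at −20 °C gives (5R)-5-hydroxy-N-methoxy-N-methylhexanamide F5. Treating F5 with 2 (2.2 equiv) at −78 → 0 °C gives 3, the chelated Weinreb adduct preventing over-addition.

**Further compounds**

F1 | step 5 | (1E,3S,7R)-1-iodooct-1-ene-3,7-diol | C[C@@H](O)CCC[C@H](O)/C=C/I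
F2 | step 8 | tris(triethylsilyl) ether of 9 | C[C@@H](O[Si](CC)(CC)CC)CCC[C@H](O[Si](CC)(CC)CC)/C=C/[C@@H]1[C@H]2CC(=O)O[C@H]2C[C@H]1O[Si](CC)(CC)CC
F3 | step 8 | tris(triethylsilyl) ether of lactol 10 (free lactol OH) | C[C@@H](O[Si](CC)(CC)CC)CCC[C@H](O[Si](CC)(CC)CC)/C=C/[C@@H]1[C@H]2CC(O)O[C@H]2C[C@H]1O[Si](CC)(CC)CC
F4 | step 8 | 11,15,19-tris-O-(triethylsilyl) derivative of 14 | C[C@@H](O[Si](CC)(CC)CC)CCC[C@H](O[Si](CC)(CC)CC)/C=C/[C@@H]1[C@@H](C/C=C\CCCC(=O)O)[C@@H](O)C[C@H]1O[Si](CC)(CC)CC
F5 | step 1 | (5R)-5-hydroxy-N-methoxy-N-methylhexanamide | C[C@@H](O)CCCC(=O)N(C)OC
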